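**Retrosynthetic overview**

1. Cembrane numbering is used: C1 = ring CH carrying C15 (C16 = lactone C=O, C17 = exocyclic CH2), C3/C11 = acetoxy carbons, C4/C7 = THF carbons, C8 = tertiary carbinol, C12 = lactone O–C. The plan rests on the C8(OH)–C9H2–C10H2–C11(O) segment of the 14-membered carbocycle, a 1,4-dioxygenated unit flanked by the THF oxygen (on C7) and by O12, so C9–C10 can be a hydrogenated acetylene.
2. Target ⇒ (acetylation, desilylation, C17 methylenation) seven-membered lactone ⇒ (O12–C16 lactonisation, hydrogenation) macrocyclic enyne ⇒ (ring-closing metathesis at C13=C14) acyclic propargylic diol.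
3. Propargylic diol ⇒ one-pot three-component coupling of a 2-acetyl-THF ketone (C1–C8 with C14–C16), ethynylmagnesium bromide (C9–C10) and an α-benzyloxy aldehyde (C11–C13).
4. Ketone ⇒ (R)-linalool (epoxidation/cyclisation for the THF ring, allylboration for C3, cross-metathesis and Johnson–Claisen for C1); aldehyde ⇒ (S)-2-methylglycidol.
5. Ring order: THF ring (step 1), 14-membered carbocycle (step 17), seven-membered lactone (step 20).

Key step: step 15

Remark on the chemistry: the C14 alkene is carried as an (E)-propenyl group and not as a vinyl group, because this lets C1 be set by 1,3-chirality transfer in step 8; the extra methyl leaves as propene in step 17.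
Assumption: (R)-linalool, (R)-but-3-en-2-ol, (S)-2-methylglycidol, ethynylmagnesium bromide and (−)-Ipc2B(allyl) are bought; the L-fructose-derived Shi ketone is used as a catalyst.
Abbreviations: TBS = tert-butyldimethylsilyl, TES = triethylsilyl, PMB = 4-methoxybenzyl, Bn = benzyl.

**Route**

Step 1
Reactants: 1 (R)-linalool
Product: 3 trans-furanoid linalool oxide (2R,5R), via epoxide 2 (not isolated)
Conditions: L-fructose-derived Shi ketone (0.3 equiv), Oxone (2KHSO5·KHSO4·K2SO4), K2CO3, Bu4NHSO4, MeCN–CH2(OMe)2–H2O, pH 10.5, 0 °C; then CSA (cat.), CH2Cl2, 0 °C → rt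
Reagents that add atoms: potassium peroxymonosulfate (KHSO5), [K+].[O-]S(=O)(=O)OO
Why: Shi asymmetric epoxidation attacks only the electron-rich trisubstituted alkene and, with the L-fructose-derived ketone, should give the (6S)-epoxide by catalyst control, after which acid-promoted 5-exo opening by the tertiary alcohol inverts that carbon and sets C7 (R) trans to the vinyl group, the 6-endo pyranoid isomer being the expected minor by-product.

Step 2
Reactants: 3 trans-furanoid linalool oxide
Product: 4 (2R,5R)-2-ethenyl-2-methyl-5-(prop-1-en-2-yl)oxolane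
Conditions: SOCl2, pyridine, CH2Cl2, −20 → 0 °C
Reagents that add atoms: none
Why: Chlorosulfite formation and pyridine-mediated E2 elimination of the tertiary alcohol should remove one of the six methyl hydrogens in preference to the hindered C7 methine and give the isopropenyl group without touching a stereocentre.

Step 3
Reactants: 4 diene
Product: 6 (2R,5R)-5-acetyl-2-methyloxolane-2-carbaldehyde, via bis-ozonide 5 (not isolated)
Conditions: O3, CH2Cl2, −78 °C; then Me2S, −78 °C → rt
Reagents that add atoms: ozone, [O-][O+]=O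
Why: Ozonolysis with reductive work-up cleaves both terminal alkenes at once, the vinyl group to the non-enolisable C3 aldehyde and the isopropenyl group to the C8 methyl ketone, under neutral conditions that leave C7 untouched.

Step 4
Reactants: 6 keto aldehyde
Product: 8 homoallylic alcohol (3S) with free methyl ketone, via borinate 7 (not isolated)
Conditions: (−)-Ipc2B(allyl) (1.1 equiv), Et2O, −78 °C; then NaOAc aq., 30% H2O2, 0 °C → rt
Reagents that add atoms: (−)-B-allyldiisopinocampheylborane, C=CCB([C@@H]1C[C@@H]2C[C@@H](C2(C)C)[C@H]1C)[C@@H]1C[C@@H]2C[C@@H](C2(C)C)[C@H]1C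
Why: Brown allylboration is far faster at the aldehyde than at the ketone at −78 °C and proceeds through a chair six-membered transition state whose facial sense is fixed by the isopinocampheyl groups, which should set C3 (S), while the buffered peroxide work-up avoids epimerising C7.

Step 5
Reactants: 8 homoallylic alcohol
Product: 9 C3 TBS ether of 8
Conditions: TBSOTf (1.1 equiv), 2,6-lutidine, CH2Cl2, −78 °C
Reagents that add atoms: tert-butyldimethylsilyl triflate, CC(C)(C)[Si](C)(C)OS(=O)(=O)C(F)(F)F
Why: Silyl triflate with a hindered pyridine base silylates the hindered secondary alcohol at low temperature, where the methyl ketone should not yet be converted into a silyl enol ether.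

Step 6
Reactants: 9 TBS ether
Product: 10 ethylene ketal of 9
Conditions: (Me3SiOCH2)2, TMSOTf (5 mol%), CH2Cl2, −78 → −20 °C
Reagents that add atoms: 1,2-bis(trimethylsilyloxy)ethane, C[Si](C)(C)OCCO[Si](C)(C)C
Why: Noyori ketalisation masks the ketone at low temperature without conditions that would enolise toward C7, so that the ketone function survives the hot, acidic Claisen step.

Step 7
Reactants: 10 ketal-protected terminal alkene; 11 (R)-but-3-en-2-ol (4 equiv)
Product: 12 (2R,3E,6S)-allylic alcohol
Conditions: second-generation Hoveyda–Grubbs catalyst RuCl2(=CH-C6H4-2-OiPr)(H2IMes) (5 mol%), CH2Cl2, 40 °C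
Reagents that add atoms: none
Why: Olefin cross-metathesis between a terminal alkene and an excess of a secondary allylic alcohol is normally E-selective, and the carbinol stereocentre of 11 takes no part and is carried into 12 unchanged.

Step 8
Reactants: 12 allylic alcohol
Product: 14 methyl ester with C1 (R) and (E)-propenyl group, via ketene acetal 13 (not isolated)
Conditions: MeC(OMe)3 (10 equiv), EtCO2H (cat.), 125 °C, MeOH distilled off
Reagents that add atoms: trimethyl orthoacetate, CC(OC)(OC)OC
Why: In the Johnson–Claisen rearrangement the ketene acetal reacts through a chair transition state with the carbinol methyl equatorial, so the (R)-carbinol of the (E)-allylic alcohol is transferred suprafacially to C1 (R) and the new alkene is the (E)-propenyl group that later serves as the C14 metathesis handle.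

Step 9
Reactants: 14 ketal ester
Product: 15 methyl (3R,5S)-5-[(2R,5R)-5-acetyl-2-methyloxolan-2-yl]-5-(TBSO)-3-[(E)-prop-1-enyl]pentanoate
Conditions: PPTS, acetone–H2O (10:1), 60 °C
Reagents that add atoms: water, O
Why: Mild acid-catalysed ketal hydrolysis releases the methyl ketone while the hindered secondary TBS ether and the ester survive, and the acid is weak enough that enolisation toward C7 should be negligible.

Step 10
Reactants: 16 (S)-2-methylglycidol
Product: 17 (R)-2-{[(4-methoxybenzyl)oxy]methyl}-2-methyloxirane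
Conditions: NaH, 4-MeOC6H4CH2Cl, Bu4NI (cat.), THF–DMF, 0 °C → rt
Reagents that add atoms: 4-methoxybenzyl chloride, COc1ccc(CCl)cc1
Why: Williamson etherification of the primary alkoxide leaves the epoxide and the quaternary stereocentre untouched (the descriptor changes only through the priority rules).

Step 11
Reactants: 17 PMB glycidyl ether
Product: 18 (R)-1-[(4-methoxybenzyl)oxy]-2-methylbut-3-en-2-ol
Conditions: Me3S+ I− (4 equiv), n-BuLi (4 equiv), THF, −10 °C → rt
Reagents that add atoms: trimethylsulfonium iodide, C[S+](C)C.[I-]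
Why: In this epoxide-to-allylic-alcohol homologation dimethylsulfonium methylide opens the epoxide at its CH2 terminus and the sulfonium betaine eliminates dimethyl sulfide, so the quaternary centre keeps its configuration and gains the vinyl group (C13).

Step 12
Reactants: 18 tertiary allylic alcohol
Product: 19 tertiary benzyl ether of 18
Conditions: NaH, BnBr, Bu4NI (cat.), DMF, 0 °C → rt
Reagents that add atoms: benzyl bromide, BrCc1ccccc1
Why: Williamson benzylation of the tertiary alkoxide with iodide catalysis installs the chelating, hydrogenolysable group on O12, and the neighbouring PMB ether cannot migrate as a silyl group would.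

Step 13
Reactants: 19 bis-ether
Product: 20 (R)-2-(benzyloxy)-2-methylbut-3-en-1-ol
Conditions: DDQ, CH2Cl2–pH 7 buffer, 0 °C
Reagents that add atoms: none
Why: DDQ cleaves the electron-rich PMB ether oxidatively (benzylic hydride abstraction, then hydrolysis) and leaves the plain benzyl ether and the alkene alone.

Step 14
Reactants: 20 primary alcohol
Product: 21 (R)-2-(benzyloxy)-2-methylbut-3-enal
Conditions: Dess–Martin periodinane, NaHCO3, CH2Cl2, 0 °C → rt
Reagents that add atoms: none
Why: Dess–Martin oxidation under buffered conditions gives the aldehyde, which has a quaternary α-carbon and therefore cannot epimerise or enolise.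

Step 15
Reactants: 15 methyl ketone; 22 ethynylmagnesium bromide (1.2 equiv); 21 aldehyde (1.8 equiv)
Product: 25 C8,C11-propargylic diol (8R,11R), via magnesium alkoxide 23 (not isolated), via alkynylmagnesium species 24 (not isolated)
Conditions: 15, THF, −78 °C; 22 (0.5 M in THF), −78 → −30 °C; iPrMgCl·LiCl (1.4 equiv), −20 → 0 °C; 21, −78 → −20 °C; NH4Cl aq.
Reagents that add atoms: none
Why: This is a sequential double carbonyl addition of an acetylene dianion equivalent, the closest known reaction type being chelation-controlled addition of alkynyl Grignard reagents to α-alkoxy ketones and aldehydes: ethynylmagnesium bromide adds to the C8 ketone to give alkoxide 23, iPrMgCl·LiCl removes the acetylenic proton to give 24 (an acid–base exchange at or below 0 °C that should outrun addition of this hindered Grignard to the methyl ester), and 24 adds to aldehyde 21. No ring is closed; the step forms C8–C9 and C10–C11. C8 is set by a five-membered magnesium chelate between the THF oxygen and the ketone oxygen, which exposes the face on the side of the C7 hydrogen and should give (8R). C11 is set by the five-membered chelate between the benzyloxy oxygen and the aldehyde oxygen, with attack past the C12 methyl and anti to the larger vinyl group to give (11R); this is the weaker of the two biases. The step needs ketone-over-ester chemoselectivity, secured by the chelate-activated α-alkoxy ketone and the low temperature, and an aldehyde that cannot enolise, secured by the quaternary C12.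

Step 16
Reactants: 25 propargylic diol
Product: 26 C8,C11-bis-TES ether
Conditions: TESOTf (3 equiv), 2,6-lutidine, CH2Cl2, −78 → 0 °C
Reagents that add atoms: triethylsilyl triflate, CC[Si](CC)(CC)OS(=O)(=O)C(F)(F)F
Why: The silyl triflate is reactive enough to cap both the secondary and the tertiary propargylic hydroxyl, which removes acidic protons before metathesis and enolate chemistry and leaves O12 as the only oxygen to be unveiled for lactonisation.

Step 17
Reactants: 26 bis-TES ether
Product: 27 14-membered cycloalkenyne (C13=C14, C9≡C10)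
Conditions: second-generation Grubbs catalyst RuCl2(=CHPh)(PCy3)(H2IMes) (15 mol%), toluene (1 mM), 80 °C
Reagents that add atoms: none
Why: In this ring-closing metathesis the catalyst should load at the less hindered propenyl end and close onto the C12 vinyl group with loss of propene (the C13=C14 geometry is irrelevant), while the alkyne, flanked by two fully substituted silyloxy carbons, should be too hindered for enyne metathesis.

Step 18
Reactants: 27 cycloalkenyne
Product: 28 saturated macrocyclic hydroxy ester (free C12 OH)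
Conditions: H2 (3 atm), 10% Pd/C, EtOAc, rt
Reagents that add atoms: none
Why: Heterogeneous hydrogenation saturates the alkyne and the alkene and then hydrogenolyses the tertiary benzyl ether, silyl ethers being poor leaving groups for allylic or propargylic C–O hydrogenolysis and stable in methanol-free EtOAc.

Step 19
Reactants: 28 hydroxy ester
Product: 29 seco acid
Conditions: LiOH·H2O, THF–MeOH–H2O, rt; then 1 M HCl to pH 4, 0 °C
Reagents that add atoms: lithium hydroxide, [Li+].[OH-]
Why: Saponification of the unhindered methyl ester proceeds by acyl substitution, and the silyl ethers tolerate aqueous LiOH and a brief cold acidification.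

Step 20
Reactants: 29 seco acid
Product: 31 seven-membered lactone (O12–C16), via mixed anhydride 30 (not isolated)
Conditions: 2,4,6-Cl3C6H2COCl, Et3N, THF, rt; then DMAP, toluene (2 mM), 80 °C
Reagents that add atoms: none
Why: In the Yamaguchi lactonisation DMAP converts the mixed anhydride into an acylpyridinium ion that is captured by the tertiary C12 hydroxyl, the only free hydroxyl, in a seven-membered closure favoured over oligomerisation by high dilution and by the preorganising macrocycle.

Step 21
Reactants: 31 lactone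
Product: 32 C15 (dimethylamino)methyl lactone
Conditions: LDA (1.3 equiv), THF, −78 °C; then CH2=NMe2+ I−, −78 → 0 °C
Reagents that add atoms: Eschenmoser's salt (N,N-dimethylmethyleneiminium iodide), C=[N+](C)C.[I-]
Why: Mannich reaction of the lithium lactone enolate, C15 being the only enolisable position, with the preformed iminium salt installs C17, and the new C15 stereocentre is erased in the next step.

Step 22
Reactants: 32 Mannich base
Product: 34 α-methylene lactone (silyl ethers intact), via ammonium iodide 33 (not isolated)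
Conditions: MeI, THF–MeOH, rt; then DBU, CH2Cl2, rt
Reagents that add atoms: none
Why: Exhaustive N-methylation gives the ammonium salt, which loses trimethylamine by base-induced β-elimination (E1cB) to give the exocyclic C15=C17 alkene.

Step 23
Reactants: 34 tris-silyl ether
Product: 35 C3,C8,C11-triol
Conditions: HF·pyridine, pyridine, THF, 0 °C → rt
Reagents that add atoms: none
Why: Fluoride cleaves the two TES ethers and the TBS ether under buffered, weakly acidic conditions that the α-methylene lactone tolerates, and the triol is carried on at once to limit acyl migration to the free C3 and C11 hydroxyls.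

Step 24
Reactants: 35 triol
Product: 36 CNP0343714.1 (target)
Conditions: Ac2O, pyridine, DMAP (cat.), CH2Cl2, 0 °C → rt
Reagents that add atoms: acetic anhydride, CC(=O)OC(C)=O
Why: DMAP-catalysed acetylation esterifies the two secondary alcohols at C3 and C11, while the tertiary C8 alcohol next to the THF ring is too hindered to react under these mild conditions.

**Compound list**

1 | (R)-linalool, (3R)-3,7-dimethylocta-1,6-dien-3-ol | C=C[C@](C)(O)CCC=C(C)C | starting material
2 | (3R,6S)-6,7-epoxylinalool | C=C[C@](C)(O)CC[C@@H]1OC1(C)C | intermediate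
3 | trans-furanoid linalool oxide, 2-[(2R,5R)-5-ethenyl-5-methyloxolan-2-yl]propan-2-ol | C=C[C@@]1(C)CC[C@@H](O1)C(C)(C)O | intermediate
4 | (2R,5R)-2-ethenyl-2-methyl-5-(prop-1-en-2-yl)oxolane | C=C[C@@]1(C)CC[C@@H](O1)C(C)=C | intermediate
5 | bis-ozonide of 4 (a 1,2,4-trioxolane at each former alkene) | C1(OCOO1)[C@@]2(C)CC[C@@H](O2)C3(C)OCOO3 | intermediate
6 | (2R,5R)-5-acetyl-2-methyloxolane-2-carbaldehyde | O=C[C@@]1(C)CC[C@@H](O1)C(C)=O | intermediate
7 | diisopinocampheylborinate ester of 8 | C=CC[C@H](OB([C@@H]1C[C@@H]2C[C@@H](C2(C)C)[C@H]1C)[C@@H]1C[C@@H]2C[C@@H](C2(C)C)[C@H]1C)[C@@]1(C)CC[C@@H](O1)C(C)=O | intermediate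
8 | 1-[(2R,5R)-5-[(1S)-1-hydroxybut-3-en-1-yl]-5-methyloxolan-2-yl]ethan-1-one | C=CC[C@H](O)[C@@]1(C)CC[C@@H](O1)C(C)=O | intermediate
9 | TBS ether of 8 (C3 OTBS) | C=CC[C@H](O[Si](C)(C)C(C)(C)C)[C@@]1(C)CC[C@@H](O1)C(C)=O | intermediate
10 | ethylene ketal of 9 (2-methyl-1,3-dioxolan-2-yl at C7) | C=CC[C@H](O[Si](C)(C)C(C)(C)C)[C@@]1(C)CC[C@@H](O1)C1(C)OCCO1 | intermediate
11 | (R)-but-3-en-2-ol | C[C@@H](O)C=C | starting material
12 | (2R,3E,6S)-6-(TBSO)-6-[(2R,5R)-2-methyl-5-(2-methyl-1,3-dioxolan-2-yl)oxolan-2-yl]hex-3-en-2-ol | C[C@@H](O)/C=C/C[C@H](O[Si](C)(C)C(C)(C)C)[C@@]1(C)CC[C@@H](O1)C1(C)OCCO1 | intermediate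
13 | O-allyl O-methyl ketene acetal of 12 | C[C@@H](OC(=C)OC)/C=C/C[C@H](O[Si](C)(C)C(C)(C)C)[C@@]1(C)CC[C@@H](O1)C1(C)OCCO1 | intermediate
14 | methyl (3R,5S)-5-(TBSO)-5-[(2R,5R)-2-methyl-5-(2-methyl-1,3-dioxolan-2-yl)oxolan-2-yl]-3-[(E)-prop-1-enyl]pentanoate | C/C=C/[C@@H](CC(=O)OC)C[C@H](O[Si](C)(C)C(C)(C)C)[C@@]1(C)CC[C@@H](O1)C1(C)OCCO1 | intermediate
15 | methyl (3R,5S)-5-[(2R,5R)-5-acetyl-2-methyloxolan-2-yl]-5-(TBSO)-3-[(E)-prop-1-enyl]pentanoate (key-step ketone) | C/C=C/[C@@H](CC(=O)OC)C[C@H](O[Si](C)(C)C(C)(C)C)[C@@]1(C)CC[C@@H](O1)C(C)=O | intermediate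
16 | (S)-2-methylglycidol | C[C@]1(CO)CO1 | starting material
17 | (R)-2-{[(4-methoxybenzyl)oxy]methyl}-2-methyloxirane | C[C@]1(COCc2ccc(OC)cc2)CO1 | intermediate
18 | (R)-1-[(4-methoxybenzyl)oxy]-2-methylbut-3-en-2-ol | C=C[C@@](C)(O)COCc1ccc(OC)cc1 | intermediate
19 | (R)-2-(benzyloxy)-1-[(4-methoxybenzyl)oxy]-2-methylbut-3-ene | C=C[C@@](C)(OCc1ccccc1)COCc1ccc(OC)cc1 | intermediate
20 | (R)-2-(benzyloxy)-2-methylbut-3-en-1-ol | C=C[C@@](C)(OCc1ccccc1)CO | intermediate
21 | (R)-2-(benzyloxy)-2-methylbut-3-enal | O=C[C@](C)(OCc1ccccc1)C=C | intermediate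
22 | ethynylmagnesium bromide | C#C[Mg]Br | starting material
23 | bromomagnesium alkoxide of the (8R)-C8 ethynyl carbinol | C/C=C/[C@@H](CC(=O)OC)C[C@H](O[Si](C)(C)C(C)(C)C)[C@@]1(C)CC[C@@H](O1)[C@](C)(O[Mg]Br)C#C | intermediate
24 | C10 alkynylmagnesium chloride of 23 | C/C=C/[C@@H](CC(=O)OC)C[C@H](O[Si](C)(C)C(C)(C)C)[C@@]1(C)CC[C@@H](O1)[C@](C)(O[Mg]Br)C#C[Mg]Cl | intermediate
25 | (1R,3S,4R,7R,8R,11R,12R)-propargylic diol: C16 methyl ester, C3 OTBS, C8 OH, C11 OH, C12 OBn, C9≡C10, propenyl on C1, vinyl on C12 | C/C=C/[C@@H](CC(=O)OC)C[C@H](O[Si](C)(C)C(C)(C)C)[C@@]1(C)CC[C@@H](O1)[C@](C)(O)C#C[C@@H](O)[C@](C)(OCc1ccccc1)C=C | intermediate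
26 | C8,C11-bis-TES ether of 25 | C/C=C/[C@@H](CC(=O)OC)C[C@H](O[Si](C)(C)C(C)(C)C)[C@@]1(C)CC[C@@H](O1)[C@](C)(O[Si](CC)(CC)CC)C#C[C@@H](O[Si](CC)(CC)CC)[C@](C)(OCc1ccccc1)C=C | intermediate
27 | 14-membered cycloalkenyne (C13=C14, C9≡C10; C12 OBn, C8/C11 OTES, C3 OTBS, C16 methyl ester) | C1=C[C@@H](CC(=O)OC)C[C@H](O[Si](C)(C)C(C)(C)C)[C@@]2(C)CC[C@@H](O2)[C@](C)(O[Si](CC)(CC)CC)C#C[C@@H](O[Si](CC)(CC)CC)[C@]1(C)OCc1ccccc1 | intermediate
28 | saturated macrocyclic hydroxy ester (C12 OH, C16 methyl ester) | C1C[C@@H](CC(=O)OC)C[C@H](O[Si](C)(C)C(C)(C)C)[C@@]2(C)CC[C@@H](O2)[C@](C)(O[Si](CC)(CC)CC)CC[C@@H](O[Si](CC)(CC)CC)[C@]1(C)O | intermediate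
29 | seco acid (C12 OH, C16 CO2H) | C1C[C@@H](CC(=O)O)C[C@H](O[Si](C)(C)C(C)(C)C)[C@@]2(C)CC[C@@H](O2)[C@](C)(O[Si](CC)(CC)CC)CC[C@@H](O[Si](CC)(CC)CC)[C@]1(C)O | intermediate
30 | mixed anhydride of 29 with 2,4,6-trichlorobenzoic acid | C1C[C@@H](CC(=O)OC(=O)c3c(Cl)cc(Cl)cc3Cl)C[C@H](O[Si](C)(C)C(C)(C)C)[C@@]2(C)CC[C@@H](O2)[C@](C)(O[Si](CC)(CC)CC)CC[C@@H](O[Si](CC)(CC)CC)[C@]1(C)O | intermediate
31 | seven-membered lactone (O12–C16; C3 OTBS, C8/C11 OTES) | C1C(=O)O[C@]2(C)CC[C@@H]1C[C@H](O[Si](C)(C)C(C)(C)C)[C@@]1(C)CC[C@@H](O1)[C@](C)(O[Si](CC)(CC)CC)CC[C@H]2O[Si](CC)(CC)CC | intermediate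
32 | C15 (dimethylamino)methyl lactone (C15 epimers) | CN(C)CC1C(=O)O[C@]2(C)CC[C@@H]1C[C@H](O[Si](C)(C)C(C)(C)C)[C@@]1(C)CC[C@@H](O1)[C@](C)(O[Si](CC)(CC)CC)CC[C@H]2O[Si](CC)(CC)CC | intermediate
33 | trimethylammonium iodide of 32 | C[N+](C)(C)CC1C(=O)O[C@]2(C)CC[C@@H]1C[C@H](O[Si](C)(C)C(C)(C)C)[C@@]1(C)CC[C@@H](O1)[C@](C)(O[Si](CC)(CC)CC)CC[C@H]2O[Si](CC)(CC)CC.[I-] | intermediate
34 | α-methylene lactone (C3 OTBS, C8/C11 OTES) | C=C1C(=O)O[C@]2(C)CC[C@@H]1C[C@H](O[Si](C)(C)C(C)(C)C)[C@@]1(C)CC[C@@H](O1)[C@](C)(O[Si](CC)(CC)CC)CC[C@H]2O[Si](CC)(CC)CC | intermediate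
35 | α-methylene lactone C3,C8,C11-triol | C=C1C(=O)O[C@]2(C)CC[C@@H]1C[C@H](O)[C@@]1(C)CC[C@@H](O1)[C@](C)(O)CC[C@H]2O | intermediate
36 | CNP0343714.1, (1R,3S,4R,7R,8R,11R,12R)-3,11-diacetate | C=C1C(=O)O[C@]2(C)CC[C@@H]1C[C@H](OC(C)=O)[C@@]1(C)CC[C@@H](O1)[C@](C)(O)CC[C@H]2OC(C)=O | target

**Step count and risks**

Total step count: 24. Longest linear sequence: 19 steps (steps 1–9, then 15–24); the aldehyde branch is steps 10–14.

Step 15 is the step most likely to fail. The facial selectivity at C11 may be poor, because methyl and vinyl on C12 differ little in size within the magnesium chelate; attack of the metalating Grignard on the methyl ester is a lesser concern. The fallback sets out from 25 obtained as a mixture with its C11 epimer. MnO2 (CH2Cl2, rt) should oxidise only the secondary propargylic alcohol and give the C11 ynone F1. Corey–Bakshi–Shibata reduction with (S)-2-methyl-CBS-oxazaborolidine and catecholborane (toluene, −78 °C), with the slim alkynyl group as the small substituent and the quaternary C12 as the large one, then sets C11 (R) by reagent control. The fallback comes back to the route at 25.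

Step 17 is next. Ring closure may be slow at the two hindered alkenes, so that oligomerisation or enyne metathesis at the alkyne competes. The fallback sets out from 26. Co2(CO)8 (CH2Cl2, rt) gives the alkyne–hexacarbonyldicobalt complex F2, which blocks enyne metathesis and bends the C8–C9–C10–C11 axis so that the chain ends approach each other. Ring-closing metathesis (second-generation Grubbs catalyst, CH2Cl2, 40 °C) gives the macrocyclic cobalt complex F3. Oxidative decomplexation with (NH4)2Ce(NO3)6 (acetone, −78 → 0 °C) returns the free alkyne, and the fallback comes back to the route at 27.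

Step 20 is third. Acylation of the tertiary C12 hydroxyl, which sits next to the C11 silyl ether, may be too slow, so that the activated acid dimerises or is consumed by the reagent. The fallback sets out from 28 and skips the seco acid. KN(SiMe3)2 (1.05 equiv, THF, 2 mM, −40 → 0 °C, then AcOH) deprotonates the tertiary alcohol, and the alkoxide attacks the methyl ester in an intramolecular transesterification; the nucleophile is activated and not the acyl group. The fallback comes back to the route at 31 and makes no new compound (F0).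

**Further compounds**

F1 | step 15 | C11 ynone of 25 (C8 OH free) | C/C=C/[C@@H](CC(=O)OC)C[C@H](O[Si](C)(C)C(C)(C)C)[C@@]1(C)CC[C@@H](O1)[C@](C)(O)C#CC(=O)[C@](C)(OCc1ccccc1)C=C
F2 | step 17 | alkyne–hexacarbonyldicobalt complex of 26 | C/C=C/[C@@H](CC(=O)OC)C[C@H](O[Si](C)(C)C(C)(C)C)[C@@]1(C)CC[C@@H](O1)[C@](C)(O[Si](CC)(CC)CC)C23[Co]4(=C=O)(=C=O)(=C=O)[Co]2(=C=O)(=C=O)(=C=O)C34[C@@H](O[Si](CC)(CC)CC)[C@](C)(OCc1ccccc1)C=C
F3 | step 17 | alkyne–hexacarbonyldicobalt complex of 27 | C1=C[C@@H](CC(=O)OC)C[C@H](O[Si](C)(C)C(C)(C)C)[C@@]2(C)CC[C@@H](O2)[C@](C)(O[Si](CC)(CC)CC)C34[Co]5(=C=O)(=C=O)(=C=O)[Co]3(=C=O)(=C=O)(=C=O)C45[C@@H](O[Si](CC)(CC)CC)[C@]1(C)OCc1ccccc1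
F0 | step 20 | none | none
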